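**Retrosynthetic overview**
- Target 16 is a single, unsubstituted 35-membered lactone ring (34 carbons and one oxygen, no stereocentre). Opening the C1–O ester bond gives 34-hydroxytetratriacontanoic acid 14.
- 14 comes from the symmetric tetratriacontanedioic acid 10 by desymmetrisation: diester, half-saponification, borane reduction of the free acid end, saponification.
- The strategy rests on the unbranched chain C1–C34 (C1 the lactone carbonyl, C34 the O-bound CH2) dividing as C1–C6 / C7–C28 / C29–C34. The C6–C7 and C28–C29 bonds are disconnected to docosanedioyl dichloride 5 and two molecules of the cyclohexanone enamine 3.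
- Each six-membered carbocycle is a masked six-carbon acid arm: its ring carbonyl carbon becomes C1 or C34 after retro-Claisen opening, and the ketones left at C7 and C28 are removed by Wolff–Kishner reduction. No ring is built before the end; the macrolactone is the only ring closed (step 10).

Key step: step 3

Assumption: cyclohexanone, morpholine and docosanedioic acid are taken as purchased; the target SMILES holds no stereocentre, so no configuration has to be set.

**Route**

Step 1
Reactants: 1 cyclohexanone; 2 morpholine
Product: 3 4-(cyclohex-1-en-1-yl)morpholine
Conditions: TsOH·H2O (cat.), toluene, reflux, Dean–Stark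
Reagents that add atoms: none
Why: Acid-catalysed condensation of a secondary amine with a ketone under azeotropic removal of water gives the enamine (Stork enamine formation), which is purified by distillation.

Step 2
Reactants: 4 docosanedioic acid
Product: 5 docosanedioyl dichloride
Conditions: (COCl)2 (2.5 equiv), DMF (cat.), toluene, 0 °C to 45 °C; evaporate
Reagents that add atoms: oxalyl chloride, ClC(=O)C(Cl)=O
Why: DMF-catalysed (Vilsmeier-type) chlorination converts both carboxyl groups to acyl chlorides with only gaseous by-products, so crude 5 can be used directly.

Step 3
Reactants: 3 4-(cyclohex-1-en-1-yl)morpholine (2.3 equiv); 5 docosanedioyl dichloride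
Product: 7 1,22-bis(2-hydroxycyclohex-1-en-1-yl)docosane-1,22-dione, via bis-acylenamine 6 (not isolated)
Conditions: Et3N (2.2 equiv), CHCl3, 35 °C, slow addition of 5, then rt; then 6 M aq HCl, reflux
Reagents that add atoms: water, O
Why: The enamine β-carbon of 3 attacks each acyl chloride terminus of 5 (directly, or by intercepting the ketene that Et3N can form from 5), Et3N takes up the HCl to leave the neutral 2-acylenamine 6, and hot aqueous HCl hydrolyses both vinylogous amides to the 2-acylcyclohexanones, which rest as the hydrogen-bonded enols 7. The closest known reaction type is the Stork enamine acylation as applied to diacid dichlorides for two-directional chain extension. The step closes no ring and creates no stereocentre (C2 of each six-membered ring is sp2 in the enol); it forms the C6–C7 and C28–C29 bonds and places all thirty-four chain carbons in one molecule. The selectivity needed is C- over N-acylation, one acyl group per ring and reaction at both chain ends: N-acylation is reversible and funnels to the C-acyl product, the vinylogous amide 6 is too electron-poor to be acylated again, and the slight excess of 3 with slow addition of 5 should drive both termini to react.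

Step 4
Reactants: 7 1,22-bis(2-hydroxycyclohex-1-en-1-yl)docosane-1,22-dione
Product: 8 7,28-dioxotetratriacontanedioic acid
Conditions: NaOH (aq, excess), EtOH, reflux; then aq HCl to pH 1
Reagents that add atoms: sodium hydroxide, [Na+].[OH-]
Why: Retro-Claisen cleavage of a β-diketone: hydroxide adds to the ring carbonyl, which accepts nucleophiles more readily than the open-chain one, and the ring C1–C2 bond breaks to unroll each ring into a six-carbon carboxylate arm, the usual course for 2-acylcyclohexanones.

Step 5
Reactants: 8 7,28-dioxotetratriacontanedioic acid
Product: 10 tetratriacontanedioic acid, via bis-hydrazone 9 (not isolated)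
Conditions: N2H4·H2O, KOH, diethylene glycol, 130 °C, then 200 °C with removal of water; then aq HCl
Reagents that add atoms: none
Why: Wolff–Kishner reduction in the Huang-Minlon modification turns each hydrazone into CH2 with loss of N2, and the carboxylate ends are inert to the conditions.

Step 6
Reactants: 10 tetratriacontanedioic acid
Product: 11 dimethyl tetratriacontanedioate
Conditions: MeOH (excess), H2SO4 (cat.), toluene, reflux
Reagents that add atoms: methanol, CO
Why: Fischer esterification driven by excess methanol gives a diester that dissolves in warm toluene or THF, so the following steps can be run in solution.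

Step 7
Reactants: 11 dimethyl tetratriacontanedioate
Product: 12 34-methoxy-34-oxotetratriacontanoic acid
Conditions: KOH (1.0 equiv), THF/MeOH, 45 °C; then 1 M aq HCl
Reagents that add atoms: potassium hydroxide, [K+].[OH-]
Why: Mono-saponification with one equivalent of hydroxide is statistical, helped by precipitation of the half-ester potassium salt, which withdraws it from the second hydrolysis; recovered 11 and over-hydrolysed 10 are separated and recycled.

Step 8
Reactants: 12 34-methoxy-34-oxotetratriacontanoic acid
Product: 13 methyl 34-hydroxytetratriacontanoate
Conditions: BH3·SMe2 (1.5 equiv), THF, 0 °C to 35 °C; then H2O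
Reagents that add atoms: none
Why: Chemoselective borane reduction: the electrophilic reductant reduces a carboxylic acid much faster than an ester, so the acid end should go to the primary alcohol while the methyl ester survives.

Step 9
Reactants: 13 methyl 34-hydroxytetratriacontanoate
Product: 14 34-hydroxytetratriacontanoic acid
Conditions: KOH, THF/MeOH/H2O, 60 °C; then aq HCl
Reagents that add atoms: potassium hydroxide, [K+].[OH-]
Why: Plain ester saponification with no other base-sensitive group present; acidification should precipitate the hydroxy acid.

Step 10
Reactants: 14 34-hydroxytetratriacontanoic acid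
Product: 16 oxacyclopentatriacontan-2-one, via mixed anhydride 15 (not isolated)
Conditions: 2,4,6-trichlorobenzoyl chloride, Et3N, THF, 40 °C; then slow addition to DMAP (excess), toluene, reflux, about 1 mM
Reagents that add atoms: none
Why: Yamaguchi macrolactonisation: DMAP attacks the unhindered aliphatic carbonyl of the mixed anhydride, and under high dilution the C34 hydroxyl should close the strain-free 35-membered ring by acyl substitution in preference to oligomerisation.

**Compound list**
1 | cyclohexanone | O=C1CCCCC1 | starting material
2 | morpholine | C1COCCN1 | starting material
3 | 4-(cyclohex-1-en-1-yl)morpholine | C1(N2CCOCC2)=CCCCC1 | intermediate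
4 | docosanedioic acid | OC(=O)CCCCCCCCCCCCCCCCCCCCC(O)=O | starting material
5 | docosanedioyl dichloride | ClC(=O)CCCCCCCCCCCCCCCCCCCCC(Cl)=O | intermediate
6 | 1,22-bis(2-morpholinocyclohex-1-en-1-yl)docosane-1,22-dione (bis-acylenamine, formed in the flask, not isolated) | O=C(C1=C(N2CCOCC2)CCCC1)CCCCCCCCCCCCCCCCCCCCC(=O)C1=C(N2CCOCC2)CCCC1 | intermediate
7 | 1,22-bis(2-hydroxycyclohex-1-en-1-yl)docosane-1,22-dione (enol form of the bis-β-diketone) | O=C(C1=C(O)CCCC1)CCCCCCCCCCCCCCCCCCCCC(=O)C1=C(O)CCCC1 | intermediate
8 | 7,28-dioxotetratriacontanedioic acid | OC(=O)CCCCCC(=O)CCCCCCCCCCCCCCCCCCCCC(=O)CCCCCC(O)=O | intermediate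
9 | 7,28-dihydrazinylidenetetratriacontanedioic acid (bis-hydrazone, formed in the flask, not isolated) | OC(=O)CCCCCC(=NN)CCCCCCCCCCCCCCCCCCCCC(=NN)CCCCCC(O)=O | intermediate
10 | tetratriacontanedioic acid | OC(=O)CCCCCCCCCCCCCCCCCCCCCCCCCCCCCCCCC(O)=O | intermediate
11 | dimethyl tetratriacontanedioate | COC(=O)CCCCCCCCCCCCCCCCCCCCCCCCCCCCCCCCC(=O)OC | intermediate
12 | 34-methoxy-34-oxotetratriacontanoic acid | COC(=O)CCCCCCCCCCCCCCCCCCCCCCCCCCCCCCCCC(O)=O | intermediate
13 | methyl 34-hydroxytetratriacontanoate | COC(=O)CCCCCCCCCCCCCCCCCCCCCCCCCCCCCCCCCO | intermediate
14 | 34-hydroxytetratriacontanoic acid | OC(=O)CCCCCCCCCCCCCCCCCCCCCCCCCCCCCCCCCO | intermediate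
15 | 34-hydroxytetratriacontanoic 2,4,6-trichlorobenzoic anhydride (formed in the flask, not isolated) | OCCCCCCCCCCCCCCCCCCCCCCCCCCCCCCCCCC(=O)OC(=O)c1c(Cl)cc(Cl)cc1Cl | intermediate
16 | oxacyclopentatriacontan-2-one (34-tetratriacontanolide) | O=C1CCCCCCCCCCCCCCCCCCCCCCCCCCCCCCCCCO1 | target

**Step count**
Total steps: 10. Longest linear sequence: 9 steps (step 2 or step 1, then steps 3 to 10).

**Steps most likely to fail**

Step 7 (half-saponification). The two ester groups are far apart and react at nearly the same rate, so the hydrolysis may run on to the diacid or stall at the sparingly soluble diester, leaving little half ester. Fallback, from dimethyl ester 11: reduction of both esters with LiAlH4 in THF at reflux would give tetratriacontane-1,34-diol F2. Heating this diol with 48% aqueous HBr in toluene, a two-phase method known to stop α,ω-diols largely at the monobromide, should give 34-bromotetratriacontan-1-ol F3. Oxidation of the remaining alcohol (TEMPO cat., PhI(OAc)2, CH2Cl2/MeCN/H2O) would give 34-bromotetratriacontanoic acid F4. Intramolecular O-alkylation of its caesium carboxylate (Cs2CO3, DMF, 80 °C, slow addition, high dilution) would close the lactone and come back to the route at target 16, by-passing 12 to 15.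

Step 3 (double enamine acylation). Dehydrochlorination of the acid chloride by Et3N to a ketene that dimerises, or acylation at only one chain end, may give tars and half-reacted material instead of the bis-β-diketone. Fallback, from dichloride 5: treatment with 1H-benzotriazole and Et3N in CH2Cl2 would give 1,22-bis(1H-benzotriazol-1-yl)docosane-1,22-dione F1, a stable bis-acylating agent much less prone to ketene formation. Soft enolisation of cyclohexanone 1 (excess) with MgBr2·OEt2 and i-Pr2NEt in CH2Cl2 and C-acylation by F1 should give the bis-β-diketone directly, its magnesium chelate resisting a second acylation. This forms the same C6–C7 and C28–C29 bonds and comes back to the route at 7.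

Step 10 (macrolactonisation). Intermolecular esterification may compete with ring closure and give the 70-membered diolide and linear oligomers, made worse if the activated hydroxy acid is poorly soluble. Fallback, from hydroxy acid 14: Mitsunobu macrolactonisation (PPh3, DIAD, toluene/THF, slow addition, high dilution) activates the primary C34 hydroxyl as an alkoxyphosphonium ion and lets the carboxylate close the ring by O-alkylation, so no activated acyl species accumulates. It comes back to the route at 16 and makes no compound beyond those listed (F0).

**Further compounds**
F1 | step 3 | 1,22-bis(1H-benzotriazol-1-yl)docosane-1,22-dione | O=C(n1nnc2ccccc12)CCCCCCCCCCCCCCCCCCCCC(=O)n1nnc2ccccc12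
F2 | step 7 | tetratriacontane-1,34-diol | OCCCCCCCCCCCCCCCCCCCCCCCCCCCCCCCCCCO
F3 | step 7 | 34-bromotetratriacontan-1-ol | OCCCCCCCCCCCCCCCCCCCCCCCCCCCCCCCCCCBr
F4 | step 7 | 34-bromotetratriacontanoic acid | OC(=O)CCCCCCCCCCCCCCCCCCCCCCCCCCCCCCCCCBr
F0 | step 10 | none | none
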